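**Strategy.** Ring B (C5–C10) with its C6 oxygen, C7 isopropyl and C10 methyl is the carbon skeleton of (−)-menthone. The route cuts the menthone ring at C5–C6, annulates ring A across the freed C5 aldehyde and C10, and then re-forms the same C5–C6 bond. In that step the C6 acyl radical of a selenoester adds 6-exo to C5, the β-carbon of the ring-A enone, which closes ring B; base equilibration of the 3,6-diketone relays the C10 quaternary centre to C4, C5 and C7. The step exploits the 1,4 relation of the C3 and C6 oxygens. Its precursor is a 4,4-disubstituted 2-methylcyclohexenone with a selenoester side chain.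

Key step: step 5

Remarks on the chemistry:
- Eudesmane numbering is used: ring A = C1–C5, C10; ring B = C5–C10; C14 is the methyl on C10, C15 the methyl on C4; β is the face of the C10 methyl.
- The L-proline-derived sulfonamide catalyst in step 3 is assumed to give the (S) quaternary centre; if the sense is opposite, its enantiomer is used.
- The configuration α to the aldehyde in 5 is erased in step 3 and does not matter.

Step 1
Reactants: 1 (−)-menthone
Product: 3 kinetic trimethylsilyl enol ether of menthone, via lithium enolate 2 (not isolated)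
Conditions: LiN(iPr)2, THF, −78 °C; then Me3SiCl, −78 °C to rt
Reagents that add atoms: chlorotrimethylsilane C[Si](C)(C)Cl
Why: Kinetic deprotonation by the hindered amide base takes a proton from the CH2 next to the carbonyl (future C5) and not from the isopropyl-bearing methine, and O-silylation traps the regiodefined enolate (kinetic enolate trapping); no stereocentre is formed and C7 is untouched.

Step 2
Reactants: 3 silyl enol ether
Product: 5 (2S,5R)-5-methyl-6-oxo-2-(propan-2-yl)hexanoic acid, via methoxy hydroperoxide 4 (not isolated)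
Conditions: O3, CH2Cl2/MeOH, −78 °C; then Me2S, −78 °C to rt
Reagents that add atoms: ozone [O-][O+]=O
Why: Ozonolysis of a silyl enol ether cleaves C5=C6 so that the silyloxy carbon (C6) becomes the carboxylic acid and C5 the aldehyde once Me2S has reduced the hydroperoxide; C7 is not touched.

Step 3
Reactants: 5 aldehyde acid; 6 ethyl vinyl ketone
Product: 8 (2S)-4-[(1S)-1,3-dimethyl-4-oxocyclohex-2-en-1-yl]-2-(propan-2-yl)butanoic acid, via Michael adduct 7 (not isolated)
Conditions: (S)-N-(4-dodecylphenylsulfonyl)pyrrolidine-2-carboxamide (20 mol%), BnNH2, 4 Å molecular sieves, ClCH2CH2Cl, rt to 40 °C; dilute HCl work-up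
Reagents that add atoms: none
Why: Enamine Michael addition of the α-branched aldehyde to the vinyl ketone followed by intramolecular aldol condensation (organocatalytic Robinson-type annulation) builds ring A, and the chiral proline sulfonamide shields one face of the planar aldehyde enamine and so sets the quaternary centre C10.

Step 4
Reactants: 8 enone acid
Product: 9 Se-phenyl selenoester of 8
Conditions: (PhSe)2, Bu3P, CH2Cl2, rt
Reagents that add atoms: diphenyl diselenide c1ccc(cc1)[Se][Se]c1ccccc1
Why: The phosphine and the diselenide activate the acid as an acyloxyphosphonium ion that benzeneselenolate captures (redox condensation to an acyl selenide), which leaves the hindered enone and C7 untouched.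

Step 5
Reactants: 9 selenoester
Product: 11 trans-fused (4S,5S,7S,10S)-eudesmane-3,6-dione, via cis-fused dione 10 (not isolated)
Conditions: Bu3SnH (slow addition), AIBN (cat.), PhH (high dilution), 80 °C; then NaOMe (0.3 equiv), MeOH, 40 °C
Reagents that add atoms: none
Why: The stannyl radical abstracts PhSe from 9 to give the C6 acyl radical, which adds to C5, the β-carbon of the ring-A enone, and the resulting C4 α-keto radical takes hydrogen from Bu3SnH; the closest known reaction type is the tin hydride-mediated cyclisation of acyl selenides onto electron-poor alkenes. Ring B (C5–C6–C7–C8–C9–C10) closes in the 6-exo-trig mode, with the quaternary C10 inside the forming ring (gem-dialkyl effect). The tether on C10 can reach only the α face of C5, so the kinetic product 10 is cis-fused; NaOMe then enolises the C6 ketone towards C5 and C7 and the C3 ketone towards C4. At equilibrium C5 should carry its hydrogen trans to the C10 methyl (trans-decalin, as in 5α-6-keto steroids), C4 its methyl equatorial (a 4β-methyl would be 1,3-diaxial to the C10 methyl) and C7 its isopropyl equatorial, so all three centres are controlled by C10. The step needs cyclisation to outrun decarbonylation and direct reduction of the acyl radical, which the electron-poor acceptor, high dilution and slow addition of Bu3SnH should secure; attack at C4 (7-endo, at the α-carbon) is polarity-mismatched.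

Step 6
Reactants: 11 trans-dione
Product: 12 (5R,7S,10S)-6-oxoeudesm-3-en-3-yl trifluoromethanesulfonate
Conditions: Tf2O, 2,6-di-tert-butyl-4-methylpyridine, CH2Cl2, −20 to 0 °C
Reagents that add atoms: triflic anhydride O=S(=O)(OS(=O)(=O)C(F)(F)F)C(F)(F)F
Why: Tf2O with a hindered pyridine converts the less hindered C3 ketone into the more substituted enol triflate (C3=C4), which fixes the position of the later double bond and erases C4, while the C6 ketone, flanked by two methine carbons, should not react (enol triflate formation).

Step 7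
Reactants: 12 keto enol triflate
Product: 13 (5R,6R,7S,10S)-6β-hydroxyeudesm-3-en-3-yl trifluoromethanesulfonate
Conditions: NaBH4, CeCl3·7H2O, MeOH/THF, −40 °C
Reagents that add atoms: none
Why: In this Luche-type reduction the axial approach to C6 from the β face is blocked by the 1,3-diaxial C10 methyl, so hydride enters from the α face and gives the axial 6β-alcohol, and the weakly basic medium should keep the β,γ-unsaturated ketone from isomerising.

Step 8
Reactants: 13 hydroxy enol triflate
Product: 14 (5R,6R,7S,10R)-eudesm-3-en-6β-ol
Conditions: Pd(OAc)2 (5 mol%), PPh3, HCO2H, Bu3N, DMF, 60 °C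
Reagents that add atoms: none
Why: Palladium-catalysed formate reduction of the enol triflate (oxidative addition to zerovalent palladium, formate-to-hydride exchange with loss of CO2, reductive elimination) replaces OTf by H with the double bond held at C3=C4; no stereocentre is touched.

Step 9
Reactants: 14 alkenol
Product: 15 (5R,6R,7S,10R)-eudesm-3-en-6β-yl benzoate
Conditions: BzCl, DMAP, pyridine, 60 °C
Reagents that add atoms: benzoyl chloride O=C(Cl)c1ccccc1
Why: DMAP-catalysed acylation (nucleophilic catalysis) esterifies the hindered axial alcohol with retention at C6, at a stage where it is the only hydroxyl group in the molecule.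

Step 10
Reactants: 15 alkenyl benzoate
Product: 17 (3R,4R,5S,6R,7S,10S)-3α,4β-dihydroxyeudesman-6β-yl benzoate, via 3α,4α-epoxide 16 (not isolated)
Conditions: mCPBA, CH2Cl2, 0 °C; then THF, H2O, HClO4 (cat.), 0 °C to rt
Reagents that add atoms: 3-chloroperbenzoic acid OOC(=O)c1cccc(Cl)c1; water O
Why: Prilezhaev epoxidation should occur on the α face of C3=C4, away from the axial C10 methyl and the 6β-benzoate, and acid-catalysed hydrolysis opens the 3α,4α-epoxide trans-diaxially at the tertiary C4 from the β face (directly or through the neighbouring benzoate carbonyl, which also reaches C4 from the β face), giving 3α-OH and 4β-OH with the C4 methyl α.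

**Compound list**

1 | (−)-menthone, (2S,5R)-5-methyl-2-(propan-2-yl)cyclohexan-1-one | CC(C)[C@@H]1CC[C@@H](C)CC1=O | starting material
2 | lithium (3R,6S)-3-methyl-6-(propan-2-yl)cyclohex-1-en-1-olate | CC(C)[C@@H]1CC[C@@H](C)C=C1[O-].[Li+] | intermediate
3 | trimethyl{[(3R,6S)-3-methyl-6-(propan-2-yl)cyclohex-1-en-1-yl]oxy}silane | CC(C)[C@@H]1CC[C@@H](C)C=C1O[Si](C)(C)C | intermediate
4 | trimethylsilyl (2S,5R)-6-hydroperoxy-6-methoxy-5-methyl-2-(propan-2-yl)hexanoate (both C6 epimers) | C[Si](C)(C)OC(=O)[C@H](C(C)C)CC[C@@H](C)C(OC)OO | intermediate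
5 | (2S,5R)-5-methyl-6-oxo-2-(propan-2-yl)hexanoic acid | OC(=O)[C@H](C(C)C)CC[C@@H](C)C=O | intermediate
6 | pent-1-en-3-one (ethyl vinyl ketone) | CCC(=O)C=C | starting material
7 | (2S,5S)-5-formyl-5-methyl-8-oxo-2-(propan-2-yl)decanoic acid | OC(=O)[C@H](C(C)C)CC[C@](C)(C=O)CCC(=O)CC | intermediate
8 | (2S)-4-[(1S)-1,3-dimethyl-4-oxocyclohex-2-en-1-yl]-2-(propan-2-yl)butanoic acid | OC(=O)[C@H](C(C)C)CC[C@@]1(C)CCC(=O)C(C)=C1 | intermediate
9 | Se-phenyl (2S)-4-[(1S)-1,3-dimethyl-4-oxocyclohex-2-en-1-yl]-2-(propan-2-yl)butaneselenoate | O=C([Se]c1ccccc1)[C@H](C(C)C)CC[C@@]1(C)CCC(=O)C(C)=C1 | intermediate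
10 | cis-fused (5R,7S,10S)-eudesmane-3,6-dione (5β-H, both C4 epimers) | CC(C)[C@@H]1CC[C@@]2(C)CCC(=O)C(C)[C@H]2C1=O | intermediate
11 | trans-fused (4S,5S,7S,10S)-eudesmane-3,6-dione (4α-Me, 5α-H, 7β-iPr, 10β-Me) | CC(C)[C@@H]1CC[C@@]2(C)CCC(=O)[C@@H](C)[C@@H]2C1=O | intermediate
12 | (5R,7S,10S)-6-oxoeudesm-3-en-3-yl trifluoromethanesulfonate | CC(C)[C@@H]1CC[C@@]2(C)CCC(OS(=O)(=O)C(F)(F)F)=C(C)[C@@H]2C1=O | intermediate
13 | (5R,6R,7S,10S)-6β-hydroxyeudesm-3-en-3-yl trifluoromethanesulfonate | CC(C)[C@@H]1CC[C@@]2(C)CCC(OS(=O)(=O)C(F)(F)F)=C(C)[C@@H]2[C@@H]1O | intermediate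
14 | (5R,6R,7S,10R)-eudesm-3-en-6β-ol | CC(C)[C@@H]1CC[C@@]2(C)CCC=C(C)[C@@H]2[C@@H]1O | intermediate
15 | (5R,6R,7S,10R)-eudesm-3-en-6β-yl benzoate | CC(C)[C@@H]1CC[C@@]2(C)CCC=C(C)[C@@H]2[C@@H]1OC(=O)c1ccccc1 | intermediate
16 | (3R,4S,5S,6R,7S,10S)-3α,4α-epoxyeudesman-6β-yl benzoate | CC(C)[C@@H]1CC[C@@]2(C)CC[C@H]3O[C@@]3(C)[C@@H]2[C@@H]1OC(=O)c1ccccc1 | intermediate
17 | (3R,4R,5S,6R,7S,10S)-3α,4β-dihydroxyeudesman-6β-yl benzoate, (1R,2S,4aS,7R,8R,8aS)-7,8-dihydroxy-4a,8-dimethyl-2-(propan-2-yl)decahydronaphthalen-1-yl benzoate | CC(C)[C@@H]1CC[C@@]2(C)CC[C@@H](O)[C@](C)(O)[C@@H]2[C@@H]1OC(=O)c1ccccc1 | target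

**Step count and risks**

Total step count: 10. Longest linear sequence: 10 steps, from 1.

Step 5 is the most likely to fail. The acyl radical may lose CO or be reduced before it cyclises, and the cis/trans equilibrium at C5 may not lie far enough on the trans side. The fallback closes the same C5–C6 bond by polar umpolung. It sets out from 8: BH3·SMe2 (THF, −10 °C) should reduce the carboxylic acid selectively to the primary alcohol F1, and Dess–Martin periodinane gives the keto aldehyde F2. A thiazolium-derived carbene (3-benzyl-5-(2-hydroxyethyl)-4-methylthiazolium chloride, Et3N, EtOH, 70 °C) turns the aldehyde into its Breslow intermediate, which adds to C5 (intramolecular Stetter reaction). The basic medium equilibrates the diketone, and the sequence comes back to the route at 11.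

Step 3 is next. Face selection at the all-alkyl quaternary centre may be poor, and the free acid may tie up the amine catalysts as salts. The fallback uses a stoichiometric chiral auxiliary and a stepwise annulation. It sets out from 5: Me3SiCHN2 gives the methyl ester F3, and condensation with (R)-1-phenylethylamine gives the imine F4. The secondary enamine tautomer of F4 adds to 6 under auxiliary control, and aqueous acetic acid releases the keto aldehyde ester F5. KOH in aqueous MeOH at 60 °C effects aldol condensation and ester hydrolysis, and the sequence comes back at 8. The enantiomer of the amine is chosen by the same test as the catalyst.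

Step 6 is third. The less substituted C2=C3 enol triflate may form, or the C6 ketone may be triflated. The fallback fixes the regiochemistry at a separable silyl enol ether. It sets out from 11: equilibrating silylation (Me3SiCl, NaI, Et3N, MeCN, rt) gives the more substituted silyl enol ether F6, which is purified from its regioisomer. CsF and PhNTf2 in DME then convert it regiospecifically into the enol triflate, and the sequence comes back at 12.

Further compounds
F1 | step 5 | (4S)-4-[(3S)-3-(hydroxymethyl)-4-methylpentyl]-2,4-dimethylcyclohex-2-en-1-one | OC[C@H](C(C)C)CC[C@@]1(C)CCC(=O)C(C)=C1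
F2 | step 5 | (2S)-4-[(1S)-1,3-dimethyl-4-oxocyclohex-2-en-1-yl]-2-(propan-2-yl)butanal | O=C[C@H](C(C)C)CC[C@@]1(C)CCC(=O)C(C)=C1
F3 | step 3 | methyl (2S,5R)-5-methyl-6-oxo-2-(propan-2-yl)hexanoate | COC(=O)[C@H](C(C)C)CC[C@@H](C)C=O
F4 | step 3 | methyl (2S,5R,6E)-5-methyl-6-{[(1R)-1-phenylethyl]imino}-2-(propan-2-yl)hexanoate | COC(=O)[C@H](C(C)C)CC[C@@H](C)/C=N/[C@H](C)c1ccccc1
F5 | step 3 | methyl (2S,5S)-5-formyl-5-methyl-8-oxo-2-(propan-2-yl)decanoate | COC(=O)[C@H](C(C)C)CC[C@](C)(C=O)CCC(=O)CC
F6 | step 6 | (5R,7S,10S)-3-[(trimethylsilyl)oxy]eudesm-3-en-6-one | CC(C)[C@@H]1CC[C@@]2(C)CCC(O[Si](C)(C)C)=C(C)[C@@H]2C1=O
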